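## Retrosynthetic overview

1. Last bonds: C11–C12 by alkylation of a C11 sulfonyl carbanion on the bicyclic core with an ω-silyloxy (2E,6E,10E)-farnesyl bromide, then reductive desulfonylation; C8–CH3 by methyl addition to an 8-ketone; C9–C11 by thiomethylation of a regiodefined C8=C9 silyl enol ether.
2. Core: both rings of the cis-decalin come from an acyclic triene in one intramolecular Diels–Alder reaction that forms C6–C7 and C5–C10. Ring B is the new cyclohexene and ring A closes through the tether C1–C4 in the same event; a phenylsulfonyl group on C6 activates the dienophile and is removed afterwards.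
3. Enabling feature: ring B (C5–C6–C7–C8–C9–C10) carries oxygen on C8 and is cis-fused to ring A (H-5 and the C10 methyl on one face). It therefore maps onto a 2-silyloxydiene C7=C8–C9=C10 with a (Z)-C9=C10 bond (tether inside, methyl outside) and a dienophile C5=C6, joined by C1–C4; the Z geometry allows only the cis-fused mode and C3 selects the face.
4. The triene is assembled from neryl acetate (C8, C9, C10 with its methyl, C1–C3), an isobutyrate silyl ketene acetal in a Kiyooka aldol (C4 with both methyls, C5; sets C3), MeMgBr (C7) and a sulfonylmethyl phosphonate (C6).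
5. Ring order: no ring before step 11; rings A and B are formed together in step 11.

Key step: step 11

Remarks on the chemistry (assumptions):
- Stereochemical reading of the target: the string places H-5 on the same face as the C10 methyl (C5 is S because C4 outranks C10), so the decalin is cis-fused. O-3, H-5, CH3-10, C11 (on C9) and CH3-8 are on one face (β) and HO-8 on the other (α). The route is built for exactly this stereoisomer, (3S,5S,8R,9R,10S).
- Numbering: decalin carbons C1–C10 as in drimane, C11 is the carbon on C9; β is the face of the C10 methyl; TBS = tert-butyldimethylsilyl.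
- Assumption: the oxazaborolidinone from N-tosyl-D-valine is taken to deliver the 3S aldol; if the sense of induction is the opposite, the L-valine promoter is used and nothing else changes.

## Route

Step 1
Reactants: 1 neryl acetate, (2Z)-3,7-dimethylocta-2,6-dien-1-yl acetate
Product: 2 (2Z)-6,7-epoxy-3,7-dimethyloct-2-en-1-yl acetate (racemic at the epoxide)
Conditions: mCPBA (1.05 equiv), NaHCO3, CH2Cl2, 0 °C
Reagents that add atoms: 3-chloroperbenzoic acid, OOC(=O)c1cccc(Cl)c1
Why: Prilezhaev epoxidation, in which the peracid should select the remote, more electron-rich 6,7-alkene over the 2,3-alkene deactivated by the allylic acetate; the new epoxide stereocenter is racemic and is destroyed in step 2.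

Step 2
Reactants: 2 (2Z)-6,7-epoxy-3,7-dimethyloct-2-en-1-yl acetate
Product: 3 (4Z)-6-acetoxy-4-methylhex-4-enal
Conditions: H5IO6, THF–H2O, 0 °C
Reagents that add atoms: none
Why: Periodic acid hydrolyses the epoxide and cleaves the glycol (Malaprade-type cleavage) to the aldehyde and acetone without touching the (Z)-allylic acetate.

Step 3
Reactants: 3 (4Z)-6-acetoxy-4-methylhex-4-enal; 4 1-methoxy-2-methyl-1-(trimethylsilyloxy)prop-1-ene
Product: 5 methyl (3S,6Z)-8-acetoxy-3-hydroxy-2,2,6-trimethyloct-6-enoate
Conditions: N-tosyl-D-valine, BH3·THF (1 equiv each), CH2Cl2, 0 °C to rt; then 3 and 4, −78 °C; pH 7 buffer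
Reagents that add atoms: 1-methoxy-2-methyl-1-(trimethylsilyloxy)prop-1-ene (4), COC(O[Si](C)(C)C)=C(C)C
Why: Kiyooka aldol reaction (oxazaborolidinone-promoted Mukaiyama aldol), in which the chiral boron Lewis acid binds the aldehyde and leaves one face open to the silyl ketene acetal, setting C3 as S while installing C4 with both methyl groups and C5.

Step 4
Reactants: 5 methyl (3S,6Z)-8-acetoxy-3-hydroxy-2,2,6-trimethyloct-6-enoate
Product: 6 methyl (3S,6Z)-8-acetoxy-3-(tert-butyldimethylsilyloxy)-2,2,6-trimethyloct-6-enoate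
Conditions: TBSOTf, 2,6-lutidine, CH2Cl2, −78 to 0 °C
Reagents that add atoms: tert-butyldimethylsilyl triflate, CC(C)(C)[Si](C)(C)OS(=O)(=O)C(F)(F)F
Why: Silylation with the triflate is the standard way to protect a hindered secondary alcohol next to a quaternary carbon, and no stereocenter is affected.

Step 5
Reactants: 6 methyl (3S,6Z)-8-acetoxy-3-(tert-butyldimethylsilyloxy)-2,2,6-trimethyloct-6-enoate
Product: 7 (2Z,6S)-6-(tert-butyldimethylsilyloxy)-3,7,7-trimethyloct-2-ene-1,8-diol
Conditions: i-Bu2AlH (5 equiv), CH2Cl2, −78 to 0 °C; Rochelle salt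
Reagents that add atoms: none
Why: Hydride reduction with i-Bu2AlH takes the hindered methyl ester to the neopentyl alcohol and cleaves the acetate in the same operation, the silyl ether and the (Z)-alkene being inert.

Step 6
Reactants: 7 (2Z,6S)-6-(tert-butyldimethylsilyloxy)-3,7,7-trimethyloct-2-ene-1,8-diol
Product: 8 (2Z,6S)-6-(tert-butyldimethylsilyloxy)-8-hydroxy-3,7,7-trimethyloct-2-enal
Conditions: MnO2 (activated, excess), CH2Cl2, 0 °C to rt
Reagents that add atoms: none
Why: MnO2 oxidises allylic alcohols selectively, so only the allylic hydroxyl should give the (Z)-enal while the saturated neopentyl alcohol stays, and the neutral heterogeneous conditions spare the Z geometry.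

Step 7
Reactants: 8 (2Z,6S)-6-(tert-butyldimethylsilyloxy)-8-hydroxy-3,7,7-trimethyloct-2-enal
Product: 9 (3Z,7S)-7-(tert-butyldimethylsilyloxy)-4,8,8-trimethylnon-3-ene-2,9-diol (both C2 epimers)
Conditions: MeMgBr (3 equiv), THF, −78 °C
Reagents that add atoms: methylmagnesium bromide, C[Mg]Br
Why: Grignard 1,2-addition to the enal (the first equivalent is spent on the free hydroxyl) brings in C7; the new carbinol is formed without control and is removed in step 8.

Step 8
Reactants: 9 (3Z,7S)-7-(tert-butyldimethylsilyloxy)-4,8,8-trimethylnon-3-ene-2,9-diol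
Product: 10 (3S,6Z)-3-(tert-butyldimethylsilyloxy)-2,2,6-trimethyl-8-oxonon-6-enal
Conditions: Dess–Martin periodinane (2.5 equiv), NaHCO3, CH2Cl2, 0 °C to rt
Reagents that add atoms: none
Why: Dess–Martin oxidation converts both alcohols under buffered, near-neutral conditions, which should keep the (Z)-enone from isomerising; the aldehyde has no α-hydrogen and cannot epimerise.

Step 9
Reactants: 10 (3S,6Z)-3-(tert-butyldimethylsilyloxy)-2,2,6-trimethyl-8-oxonon-6-enal; 11 diethyl [(phenylsulfonyl)methyl]phosphonate
Product: 12 (3Z,7S,9E)-7-(tert-butyldimethylsilyloxy)-4,8,8-trimethyl-10-(phenylsulfonyl)deca-3,9-dien-2-one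
Conditions: 11, NaH, THF, 0 °C; then 10, −20 to 0 °C
Reagents that add atoms: diethyl [(phenylsulfonyl)methyl]phosphonate (11), CCOP(=O)(OCC)CS(=O)(=O)c1ccccc1
Why: Horner–Wadsworth–Emmons olefination, in which the stabilised and weakly basic phosphonate anion should react only with the aldehyde, give the (E)-vinyl sulfone and leave the (Z)-enone untouched.

Step 10
Reactants: 12 (3Z,7S,9E)-7-(tert-butyldimethylsilyloxy)-4,8,8-trimethyl-10-(phenylsulfonyl)deca-3,9-dien-2-one
Product: 13 (3Z,7S,9E)-2,7-bis(tert-butyldimethylsilyloxy)-4,8,8-trimethyl-10-(phenylsulfonyl)deca-1,3,9-triene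
Conditions: TBSOTf, Et3N, CH2Cl2, −78 to 0 °C
Reagents that add atoms: tert-butyldimethylsilyl triflate, CC(C)(C)[Si](C)(C)OS(=O)(=O)C(F)(F)F
Why: Soft enolisation of the methyl ketone at the α′-methyl group gives the cross-conjugated 2-silyloxydiene under kinetic control; the vinyl sulfone has no γ-hydrogen and cannot isomerise.

Step 11
Reactants: 13 (3Z,7S,9E)-2,7-bis(tert-butyldimethylsilyloxy)-4,8,8-trimethyl-10-(phenylsulfonyl)deca-1,3,9-triene
Product: 14 cis-fused cycloadduct, 3β,8-bis(tert-butyldimethylsilyloxy)-4,4,10β-trimethyl-6β-(phenylsulfonyl)-5β-H-octal-8-ene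
Conditions: toluene (0.005 M), BHT (cat.), propylene oxide (acid scavenger), sealed tube, 170 °C
Reagents that add atoms: none
Why: Concerted, asynchronous thermal [4+2] cycloaddition (intramolecular Diels–Alder reaction) between the electron-rich 2-silyloxydiene C7=C8–C9=C10 and the (E)-vinyl sulfone C5=C6; the closest known reaction types are the thermal intramolecular Diels–Alder reactions of 1-sulfonyl-1,7,9-decatrienes and of trienes with a (Z)-diene. Ring B closes as the new cyclohexene (bonds C6–C7 and C5–C10) and ring A closes at the same time through the four-carbon tether C1–C4 in the fused mode. Because the tether sits on the inside (Z) position of C10, only the transition state with the tether exo to the diene can be reached, so H-5 and the outside C10 methyl must end up cis; the same geometry puts the sulfonyl group endo, the electronically preferred orientation, and fixes C6 as 6β (removed in step 12). The diene face is chosen by C3: in the chair-like tether the silyloxy group is equatorial, the axial alternative suffering a 1,3-diaxial clash with the sulfonyl-bearing C6, which puts O-3, H-5 and the C10 methyl on one face. The step needs cis-fusion, the C3-controlled face and periselectivity over the [1,5]-hydrogen shift of the (Z)-diene; the first two are secured by the (Z)-C9=C10 geometry and the C3 stereocenter next to the gem-dimethyl carbon, the third by sulfone activation, the gem-dialkyl effect of C4 and high dilution.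

Step 12
Reactants: 14 cis-fused cycloadduct
Product: 15 cis-fused silyl enol ether, 3β,8-bis(tert-butyldimethylsilyloxy)-4,4,10β-trimethyl-5β-H-octal-8-ene
Conditions: Na(Hg) (6%), Na2HPO4, MeOH–THF, −20 °C
Reagents that add atoms: none
Why: Reductive desulfonylation by electron transfer from sodium amalgam removes the activating group and the C6 stereocenter, the phosphate buffer keeping the silyl enol ether intact.

Step 13
Reactants: 15 cis-fused silyl enol ether; 16 chloromethyl phenyl sulfide
Product: 17 3β-(tert-butyldimethylsilyloxy)-4,4,10β-trimethyl-9β-[(phenylthio)methyl]-5β-H-decalin-8-one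
Conditions: 16, TiCl4, CH2Cl2, −78 °C; cold aqueous NaHCO3 quench
Reagents that add atoms: chloromethyl phenyl sulfide (16), ClCSc1ccccc1
Why: Lewis-acid-mediated α-(phenylthio)methylation of a silyl enol ether (Mukaiyama-type alkylation through the thionium ion) is regiospecific for C9; the electrophile should enter from the exo β face of the cis-fused bicycle because ring A is folded under the α face, which sets C9 (C11 β, H α) under kinetic control.

Step 14
Reactants: 17 9β-[(phenylthio)methyl] ketone
Product: 18 3β-(tert-butyldimethylsilyloxy)-11-(phenylthio)-5β-driman-8α-ol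
Conditions: MeLi, CeCl3 (dried), THF, −78 °C
Reagents that add atoms: methyllithium (as MeCeCl2), C[Li]
Why: Organocerium 1,2-addition (Imamoto conditions) should add methyl without enolisation or β-elimination of thiophenoxide; C1 of ring A blocks the α face of C8 in a 1,3-diaxial sense, so the methyl group enters from the β face and sets C8 (CH3 β, OH α).

Step 15
Reactants: 18 3β-(tert-butyldimethylsilyloxy)-11-(phenylthio)-5β-driman-8α-ol
Product: 19 3β-(tert-butyldimethylsilyloxy)-11-(phenylsulfonyl)-5β-driman-8α-ol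
Conditions: mCPBA (2.2 equiv), NaHCO3, CH2Cl2, 0 °C
Reagents that add atoms: 3-chloroperbenzoic acid, OOC(=O)c1cccc(Cl)c1
Why: Peracid oxidation of the sulfide to the sulfone is fast and chemoselective here because the molecule has no alkene left and the tertiary alcohol and silyl ether are inert.

Step 16
Reactants: 20 (2E,6E)-farnesol
Product: 21 (2E,6E)-farnesyl acetate
Conditions: Ac2O, pyridine, DMAP (cat.), CH2Cl2, 0 °C to rt
Reagents that add atoms: acetic anhydride, CC(=O)OC(C)=O
Why: Acetylation protects the allylic alcohol and deactivates the 2,3-alkene for the following allylic oxidation.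

Step 17
Reactants: 21 (2E,6E)-farnesyl acetate
Product: 22 (2E,6E,10E)-12-hydroxy-3,7,11-trimethyldodeca-2,6,10-trien-1-yl acetate
Conditions: SeO2 (cat.), t-BuOOH, CH2Cl2, 0 °C to rt
Reagents that add atoms: tert-butyl hydroperoxide, CC(C)(C)OO
Why: Riley allylic oxidation (ene reaction then [2,3]-shift) takes the (E)-methyl group of the terminal, most electron-rich trisubstituted alkene, which gives the (E)-allylic alcohol found at the chain end of the target.

Step 18
Reactants: 22 (2E,6E,10E)-12-hydroxyfarnesyl acetate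
Product: 23 (2E,6E,10E)-12-(tert-butyldimethylsilyloxy)-3,7,11-trimethyldodeca-2,6,10-trien-1-yl acetate
Conditions: TBSCl, imidazole, DMF, rt
Reagents that add atoms: tert-butyldimethylsilyl chloride, CC(C)(C)[Si](C)(C)Cl
Why: Standard silylation of the primary allylic alcohol, chosen so that both silyl ethers of the final intermediate fall in one fluoride step.

Step 19
Reactants: 23 12-silyloxy farnesyl acetate
Product: 24 (2E,6E,10E)-12-(tert-butyldimethylsilyloxy)-3,7,11-trimethyldodeca-2,6,10-trien-1-ol
Conditions: K2CO3 (cat.), MeOH, 0 °C to rt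
Reagents that add atoms: none
Why: Base-catalysed methanolysis removes the acetate and leaves the silyl ether and the alkene geometries alone.

Step 20
Reactants: 24 12-silyloxy farnesol
Product: 25 (2E,6E,10E)-1-bromo-12-(tert-butyldimethylsilyloxy)-3,7,11-trimethyldodeca-2,6,10-triene
Conditions: CBr4, PPh3, CH2Cl2, 0 °C
Reagents that add atoms: carbon tetrabromide, BrC(Br)(Br)Br
Why: Appel bromination converts the primary allylic alcohol under neutral conditions by SN2 displacement, so neither allylic transposition nor E/Z scrambling is expected.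

Step 21
Reactants: 19 3β-(tert-butyldimethylsilyloxy)-11-(phenylsulfonyl)-5β-driman-8α-ol; 25 ω-silyloxy farnesyl bromide
Product: 27 C11-(phenylsulfonyl) bis-silyl ether of the target skeleton (C11 epimers), via dilithio sulfone dianion 26 (not isolated)
Conditions: n-BuLi (2.1 equiv), THF–HMPA, −78 °C; then 25, −78 to −30 °C
Reagents that add atoms: none
Why: Alkylation of an α-sulfonyl carbanion (Julia-type fragment coupling): the alkoxide–carbanion dianion should attack the primary allylic bromide by SN2 with retention of the E geometry, forming C11–C12; the C11 stereocenter is formed without control and is removed in step 22.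

Step 22
Reactants: 27 C11-(phenylsulfonyl) bis-silyl ether
Product: 28 3β-O,ω-O-bis(tert-butyldimethylsilyl) ether of the target
Conditions: Na(Hg) (6%), Na2HPO4, MeOH–THF, −20 °C
Reagents that add atoms: none
Why: Reductive desulfonylation with sodium amalgam; the sulfone is homoallylic and not allylic, so no double-bond migration is expected and the isolated trisubstituted alkenes and silyl ethers are not reduced.

Step 23
Reactants: 28 bis-silyl ether
Product: 29 target, the (3S,5S,8R,9R,10S) cis-fused triol as given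
Conditions: Bu4NF (excess), THF, 50 °C
Reagents that add atoms: none
Why: Fluoride-mediated desilylation frees both hydroxyls under non-acidic conditions, which protects the tertiary C8 alcohol and the allylic alcohol from elimination.

## Compound list

1 | neryl acetate, (2Z)-3,7-dimethylocta-2,6-dien-1-yl acetate | CC(=O)OC/C=C(/C)CCC=C(C)C | starting material
2 | (2Z)-6,7-epoxy-3,7-dimethyloct-2-en-1-yl acetate (racemic epoxide) | CC(=O)OC/C=C(/C)CCC1OC1(C)C | intermediate
3 | (4Z)-6-acetoxy-4-methylhex-4-enal | CC(=O)OC/C=C(/C)CCC=O | intermediate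
4 | 1-methoxy-2-methyl-1-(trimethylsilyloxy)prop-1-ene | COC(O[Si](C)(C)C)=C(C)C | starting material
5 | methyl (3S,6Z)-8-acetoxy-3-hydroxy-2,2,6-trimethyloct-6-enoate | CC(=O)OC/C=C(/C)CC[C@H](O)C(C)(C)C(=O)OC | intermediate
6 | methyl (3S,6Z)-8-acetoxy-3-(tert-butyldimethylsilyloxy)-2,2,6-trimethyloct-6-enoate | CC(=O)OC/C=C(/C)CC[C@H](O[Si](C)(C)C(C)(C)C)C(C)(C)C(=O)OC | intermediate
7 | (2Z,6S)-6-(tert-butyldimethylsilyloxy)-3,7,7-trimethyloct-2-ene-1,8-diol | OC/C=C(/C)CC[C@H](O[Si](C)(C)C(C)(C)C)C(C)(C)CO | intermediate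
8 | (2Z,6S)-6-(tert-butyldimethylsilyloxy)-8-hydroxy-3,7,7-trimethyloct-2-enal | O=C/C=C(/C)CC[C@H](O[Si](C)(C)C(C)(C)C)C(C)(C)CO | intermediate
9 | (3Z,7S)-7-(tert-butyldimethylsilyloxy)-4,8,8-trimethylnon-3-ene-2,9-diol (C2 epimers) | CC(O)/C=C(/C)CC[C@H](O[Si](C)(C)C(C)(C)C)C(C)(C)CO | intermediate
10 | (3S,6Z)-3-(tert-butyldimethylsilyloxy)-2,2,6-trimethyl-8-oxonon-6-enal | CC(=O)/C=C(/C)CC[C@H](O[Si](C)(C)C(C)(C)C)C(C)(C)C=O | intermediate
11 | diethyl [(phenylsulfonyl)methyl]phosphonate | CCOP(=O)(OCC)CS(=O)(=O)c1ccccc1 | starting material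
12 | (3Z,7S,9E)-7-(tert-butyldimethylsilyloxy)-4,8,8-trimethyl-10-(phenylsulfonyl)deca-3,9-dien-2-one | CC(=O)/C=C(/C)CC[C@H](O[Si](C)(C)C(C)(C)C)C(C)(C)/C=C/S(=O)(=O)c1ccccc1 | intermediate
13 | (3Z,7S,9E)-2,7-bis(tert-butyldimethylsilyloxy)-4,8,8-trimethyl-10-(phenylsulfonyl)deca-1,3,9-triene | C=C(O[Si](C)(C)C(C)(C)C)/C=C(/C)CC[C@H](O[Si](C)(C)C(C)(C)C)C(C)(C)/C=C/S(=O)(=O)c1ccccc1 | intermediate
14 | cis-fused cycloadduct, 3β,8-bis(tert-butyldimethylsilyloxy)-4,4,10β-trimethyl-6β-(phenylsulfonyl)-5β-H-octal-8-ene | C1(O[Si](C)(C)C(C)(C)C)=C[C@@]2(C)CC[C@H](O[Si](C)(C)C(C)(C)C)C(C)(C)[C@H]2[C@H](S(=O)(=O)c3ccccc3)C1 | intermediate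
15 | cis-fused silyl enol ether, 3β,8-bis(tert-butyldimethylsilyloxy)-4,4,10β-trimethyl-5β-H-octal-8-ene | C1(O[Si](C)(C)C(C)(C)C)=C[C@@]2(C)CC[C@H](O[Si](C)(C)C(C)(C)C)C(C)(C)[C@H]2CC1 | intermediate
16 | chloromethyl phenyl sulfide | ClCSc1ccccc1 | starting material
17 | 3β-(tert-butyldimethylsilyloxy)-4,4,10β-trimethyl-9β-[(phenylthio)methyl]-5β-H-decalin-8-one | c3ccccc3SC[C@@H]1[C@@]2(C)CC[C@H](O[Si](C)(C)C(C)(C)C)C(C)(C)[C@H]2CCC1=O | intermediate
18 | 3β-(tert-butyldimethylsilyloxy)-11-(phenylthio)-5β-driman-8α-ol | c3ccccc3SC[C@@H]1[C@@]2(C)CC[C@H](O[Si](C)(C)C(C)(C)C)C(C)(C)[C@H]2CC[C@@]1(C)O | intermediate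
19 | 3β-(tert-butyldimethylsilyloxy)-11-(phenylsulfonyl)-5β-driman-8α-ol | O=S(=O)(c3ccccc3)C[C@@H]1[C@@]2(C)CC[C@H](O[Si](C)(C)C(C)(C)C)C(C)(C)[C@H]2CC[C@@]1(C)O | intermediate
20 | (2E,6E)-farnesol | CC(C)=CCC/C(C)=C/CC/C(C)=C/CO | starting material
21 | (2E,6E)-farnesyl acetate | CC(C)=CCC/C(C)=C/CC/C(C)=C/COC(C)=O | intermediate
22 | (2E,6E,10E)-12-hydroxy-3,7,11-trimethyldodeca-2,6,10-trien-1-yl acetate | C/C(=C\CC/C(C)=C/CC/C(C)=C/COC(C)=O)CO | intermediate
23 | (2E,6E,10E)-12-(tert-butyldimethylsilyloxy)-3,7,11-trimethyldodeca-2,6,10-trien-1-yl acetate | C/C(=C\CC/C(C)=C/CC/C(C)=C/COC(C)=O)CO[Si](C)(C)C(C)(C)C | intermediate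
24 | (2E,6E,10E)-12-(tert-butyldimethylsilyloxy)-3,7,11-trimethyldodeca-2,6,10-trien-1-ol | C/C(=C\CC/C(C)=C/CC/C(C)=C/CO)CO[Si](C)(C)C(C)(C)C | intermediate
25 | (2E,6E,10E)-1-bromo-12-(tert-butyldimethylsilyloxy)-3,7,11-trimethyldodeca-2,6,10-triene | C/C(=C\CC/C(C)=C/CC/C(C)=C/CBr)CO[Si](C)(C)C(C)(C)C | intermediate
26 | dilithio sulfone dianion of 19 (C8 alkoxide, C11 carbanion) | [Li+].[Li+].O=S(=O)(c3ccccc3)[CH-][C@@H]1[C@@]2(C)CC[C@H](O[Si](C)(C)C(C)(C)C)C(C)(C)[C@H]2CC[C@@]1(C)[O-] | intermediate
27 | C11-(phenylsulfonyl) bis-silyl ether of the target skeleton (C11 epimers) | C/C(=C\CC/C(C)=C/CC/C(C)=C/CC(S(=O)(=O)c3ccccc3)[C@@H]1[C@@]2(C)CC[C@H](O[Si](C)(C)C(C)(C)C)C(C)(C)[C@H]2CC[C@@]1(C)O)CO[Si](C)(C)C(C)(C)C | intermediate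
28 | 3β-O,ω-O-bis(tert-butyldimethylsilyl) ether of the target | C/C(=C\CC/C(C)=C/CC/C(C)=C/CC[C@@H]1[C@@]2(C)CC[C@H](O[Si](C)(C)C(C)(C)C)C(C)(C)[C@H]2CC[C@@]1(C)O)CO[Si](C)(C)C(C)(C)C | intermediate
29 | target, (3S,5S,8R,9R,10S), cis-fused | C/C(=C\CC/C(C)=C/CC/C(C)=C/CC[C@@H]1[C@@]2(C)CC[C@H](O)C(C)(C)[C@H]2CC[C@@]1(C)O)CO | target

## Step count and risks

Total step count: 23. Longest linear sequence: 18 steps (steps 1–15 and 21–23); steps 16–20 make the side-chain bromide.

Steps most likely to fail:

1. Step 11. The cycloaddition of the hindered (Z)-diene may be so slow at the temperature needed that [1,5]-hydrogen migration within the diene, or thermal decay of the silyl enol ether, outruns ring closure; the facial preference set by C3 also weakens as the temperature rises. Fallback: change the activating group to nitro, which should allow the cycloaddition well below the temperature of the hydrogen shift. The fallback sets out from keto aldehyde 10. Henry addition of nitromethane (catalytic tetramethylguanidine, THF, 0 °C) gives the nitro alcohol (3Z,7S)-7-(tert-butyldimethylsilyloxy)-9-hydroxy-4,8,8-trimethyl-10-nitrodec-3-en-2-one F1. Dehydration with MsCl and Et3N gives the (E)-nitroalkene (3Z,7S,9E)-7-(tert-butyldimethylsilyloxy)-4,8,8-trimethyl-10-nitrodeca-3,9-dien-2-one F2. TBSOTf and Et3N then give the nitro triene (3Z,7S,9E)-2,7-bis(tert-butyldimethylsilyloxy)-4,8,8-trimethyl-10-nitrodeca-1,3,9-triene F3, which is heated in toluene at about 90 °C to the 6β-nitro cis-fused cycloadduct F4 by the same exo-tether, endo-activator transition state. Radical denitration (Bu3SnH, AIBN, toluene, 110 °C) returns to the route at silyl enol ether 15.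

2. Step 13. Carbon–carbon bond formation at the neopentyl-type C9 may be sluggish, so that protodesilylation to the ketone takes over, or the kinetically formed axial C9 substituent may epimerise under the Lewis acid. Fallback: form the C9–C11 bond with a carbenoid instead of a cation. The fallback sets out from silyl enol ether 15. Simmons–Smith cyclopropanation in the Furukawa variant (Et2Zn, CH2I2, CH2Cl2, 0 °C) should deliver the methylene to the same exo β face and give the siloxycyclopropane, 8α-(tert-butyldimethylsilyloxy)-8β,9β-methano derivative F5. Electrophilic ring opening at the CH2–C8 bond with Hg(OAc)2 (then aqueous NaCl) gives the 9β-[(chloromercurio)methyl] ketone F6 without touching C9. Photostimulated radical substitution with PhSSPh (benzene, sunlamp) returns to the route at ketone 17.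

3. Step 14. The methyl nucleophile may attack the wrong (α) face through a minor ring-B conformer, the adjacent axial C9 substituent hindering the β trajectory, or enolisation with β-elimination of thiophenoxide may compete. Fallback: deliver oxygen as an electrophile and the methyl hydrogen as a hydride, which reverses the stereochemical outcome for a given facial bias and avoids basic carbon nucleophiles. The fallback sets out from ketone 17. Lombardo–Takai methylenation (Zn, CH2Br2, TiCl4, THF) gives 3β-(tert-butyldimethylsilyloxy)-11-(phenylthio)-5β-drim-8(12)-ene F7. mCPBA (3.3 equiv) epoxidises the exocyclic alkene from the face that the methyl nucleophile had preferred and oxidises the sulfide, giving the 8α,12-epoxy-3β-(tert-butyldimethylsilyloxy)-11-(phenylsulfonyl)-5β-drimane F8. LiBHEt3 (THF, 0 °C) opens the epoxide at the CH2 carbon and returns to the route at hydroxy sulfone 19.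

## Further compounds

F1 | step 11 | (3Z,7S)-7-(tert-butyldimethylsilyloxy)-9-hydroxy-4,8,8-trimethyl-10-nitrodec-3-en-2-one (C9 epimers) | CC(=O)/C=C(/C)CC[C@H](O[Si](C)(C)C(C)(C)C)C(C)(C)C(O)C[N+](=O)[O-]
F2 | step 11 | (3Z,7S,9E)-7-(tert-butyldimethylsilyloxy)-4,8,8-trimethyl-10-nitrodeca-3,9-dien-2-one | CC(=O)/C=C(/C)CC[C@H](O[Si](C)(C)C(C)(C)C)C(C)(C)/C=C/[N+](=O)[O-]
F3 | step 11 | (3Z,7S,9E)-2,7-bis(tert-butyldimethylsilyloxy)-4,8,8-trimethyl-10-nitrodeca-1,3,9-triene | C=C(O[Si](C)(C)C(C)(C)C)/C=C(/C)CC[C@H](O[Si](C)(C)C(C)(C)C)C(C)(C)/C=C/[N+](=O)[O-]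
F4 | step 11 | cis-fused 6β-nitro cycloadduct, 3β,8-bis(tert-butyldimethylsilyloxy)-4,4,10β-trimethyl-6β-nitro-5β-H-octal-8-ene | C1(O[Si](C)(C)C(C)(C)C)=C[C@@]2(C)CC[C@H](O[Si](C)(C)C(C)(C)C)C(C)(C)[C@H]2[C@H]([N+](=O)[O-])C1
F5 | step 13 | siloxycyclopropane, 3β,8α-bis(tert-butyldimethylsilyloxy)-8β,9β-methano-4,4,10β-trimethyl-5β-H-decalin | C1[C@@H]2[C@@]3(C)CC[C@H](O[Si](C)(C)C(C)(C)C)C(C)(C)[C@H]3CC[C@]12O[Si](C)(C)C(C)(C)C
F6 | step 13 | 3β-(tert-butyldimethylsilyloxy)-9β-[(chloromercurio)methyl]-4,4,10β-trimethyl-5β-H-decalin-8-one | Cl[Hg]C[C@@H]1[C@@]2(C)CC[C@H](O[Si](C)(C)C(C)(C)C)C(C)(C)[C@H]2CCC1=O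
F7 | step 14 | 3β-(tert-butyldimethylsilyloxy)-11-(phenylthio)-5β-drim-8(12)-ene | c3ccccc3SC[C@@H]1[C@@]2(C)CC[C@H](O[Si](C)(C)C(C)(C)C)C(C)(C)[C@H]2CCC1=C
F8 | step 14 | 8α,12-epoxy-3β-(tert-butyldimethylsilyloxy)-11-(phenylsulfonyl)-5β-drimane | O=S(=O)(c3ccccc3)C[C@@H]1[C@@]2(C)CC[C@H](O[Si](C)(C)C(C)(C)C)C(C)(C)[C@H]2CC[C@]13CO3
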